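The dioxane ring is closed at its benzylic C7'–O bond, the oxygen being the ring-B phenol oxygen that lies ortho to the C8'–O ether. The key step exploits the free 4-OH of guaiacyl ring A, para to C7': Ag2O dehydrogenates an open-chain C8'–O–aryl ether, which still carries a plain C7'H2 group, to a p-quinone methide, and the ring-B phenol adds to C7' in the same flask. One operation thus turns a C–H bond into the ring C–O bond and sets C7' trans to C8'. C8' itself comes from a commercial enantiopure glycidyl ether through Grignard opening and a Mitsunobu inversion. A final Wittig reaction adds the enal.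

Key step: step 5

Assumption: ring A is the 4-hydroxy-3-methoxyphenyl ring and ring B the arene fused to the dioxane; C7' carries ring A and C8' carries CH2OH, so (7'S,8'S) is the trans-(2S,3S) 2,3-dihydro-1,4-benzodioxine; phenol 2 is taken as not commercial and is made in step 1.

Step 1
Reactants: 1 (3,4-dihydroxy-5-methoxybenzaldehyde, 5-hydroxyvanillin)
Product: 2 monobenzyl ether 3-(benzyloxy)-4-hydroxy-5-methoxybenzaldehyde
Conditions: NaH (2.1 equiv), DMSO, rt; BnCl (1.0 equiv), rt; then 1 M HCl
Reagents that add atoms: benzyl chloride, ClCc1ccccc1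
Why: Williamson ether synthesis on the dianion, in which the 3-phenoxide (not conjugated with the formyl group and flanked by one substituent only) is the more nucleophilic oxygen, so one equivalent of benzyl chloride should alkylate O-3 selectively; no stereocentre is formed.

Step 2
Reactants: 3 (1-(benzyloxy)-4-bromo-2-methoxybenzene); 4 ((2S)-2-[(benzyloxy)methyl]oxirane, benzyl (S)-glycidyl ether)
Product: 6 alcohol (2S)-1-(benzyloxy)-3-[4-(benzyloxy)-3-methoxyphenyl]propan-2-ol, via aryl Grignard reagent 5 (not isolated)
Conditions: Mg, THF, 45 °C; then CuI (10 mol %), 4, −30 → 0 °C; aq. NH4Cl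
Reagents that add atoms: none
Why: Copper-catalysed Grignard opening of a terminal epoxide occurs by SN2 at the unsubstituted CH2, so the stereocentre of 4 is carried unchanged into the (S)-carbinol.

Step 3
Reactants: 6 (alcohol from step 2); 2 (phenol from step 1)
Product: 7 tribenzyl ether 3-(benzyloxy)-4-{[(2R)-1-(benzyloxy)-3-[4-(benzyloxy)-3-methoxyphenyl]propan-2-yl]oxy}-5-methoxybenzaldehyde
Conditions: PPh3, DIAD, THF, 0 °C → rt
Reagents that add atoms: none
Why: Mitsunobu etherification, in which the acidic 4-OH of 2 (para to the formyl group) displaces the activated secondary alcohol with inversion, turning the (S)-carbinol into the (R)-aryl ether that becomes C8'.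

Step 4
Reactants: 7 (tribenzyl ether)
Product: 8 triol 3-hydroxy-4-{[(2R)-1-hydroxy-3-(4-hydroxy-3-methoxyphenyl)propan-2-yl]oxy}-5-methoxybenzaldehyde
Conditions: H2 (1 atm), 10% Pd/C, EtOAc, rt, stopped at full debenzylation
Reagents that add atoms: none
Why: Catalytic hydrogenolysis should cleave the two aryl benzyl ethers and the primary alkyl benzyl ether, while the non-benzylic secondary alkyl aryl ether is inert and the electron-rich aryl aldehyde is reduced only slowly in an aprotic solvent; the stereocentre is untouched.

Step 5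
Reactants: 8 (triol)
Product: 10 benzodioxane aldehyde (2S,3S)-3-(4-hydroxy-3-methoxyphenyl)-2-(hydroxymethyl)-8-methoxy-2,3-dihydro-1,4-benzodioxine-6-carbaldehyde, via p-quinone methide 9 (not isolated)
Conditions: Ag2O (1.2 equiv), dry acetone–CH2Cl2, rt, dark, N2
Reagents that add atoms: none
Why: Ag2O removes two electrons and two protons from the para-alkylated guaiacol ring A of 8 to give p-quinone methide 9, whose exocyclic carbon C7' is the electrophilic end of a vinylogous enone; the ring-B phenol oxygen ortho to the ether oxygen adds to it (intramolecular oxa-1,6-addition) and ring A re-aromatises. The closest known reaction types are the Ag2O or DDQ oxidation of 4-alkyl-2-methoxyphenols to quinone methides with capture by a pendant phenol, as in the oxidative cyclisation of 1-(2-hydroxyphenyl)-3-(4-hydroxyphenyl)propanes to flavans and in the ring-closing event of biomimetic 1,4-benzodioxane neolignan formation. The dioxane ring closes in 6-exo-trig mode onto the exocyclic C7'=C(ring A) double bond. The new stereocentre C7' is controlled by the existing C8' centre: a chair-like transition state with the CH2OH group and the cyclohexadienone ring both pseudo-equatorial should give the trans (2S,3S) ring, which is also the thermodynamic isomer should the addition reverse. The step needs chemoselective oxidation of ring A, secured because only that phenol sits on an electron-rich ring with a para CH2 group, whereas the ring-B phenol is deactivated by the formyl group and cannot form a quinone methide. Over-oxidation of the product phenol is limited by using close to one equivalent of Ag2O.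

Step 6
Reactants: 10 (benzodioxane aldehyde)
Product: 11 (7'S,8'S)-nocomtal
Conditions: Ph3P=CHCHO (1.3 equiv), toluene, 80 °C
Reagents that add atoms: (triphenylphosphoranylidene)acetaldehyde, O=CC=P(c1ccccc1)(c1ccccc1)c1ccccc1
Why: Wittig reaction with the stabilised formylmethylene ylide, which should convert the aryl aldehyde into the (E)-enal and is too weakly basic to disturb the free phenol, the primary alcohol or the ring stereocentres.

Compound list
1 | 3,4-dihydroxy-5-methoxybenzaldehyde (5-hydroxyvanillin) | COc1cc(C=O)cc(O)c1O | starting material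
2 | 3-(benzyloxy)-4-hydroxy-5-methoxybenzaldehyde | COc1cc(C=O)cc(OCc2ccccc2)c1O | intermediate
3 | 1-(benzyloxy)-4-bromo-2-methoxybenzene | COc1cc(Br)ccc1OCc1ccccc1 | starting material
4 | (2S)-2-[(benzyloxy)methyl]oxirane (benzyl (S)-glycidyl ether) | C1O[C@@H]1COCc1ccccc1 | starting material
5 | [4-(benzyloxy)-3-methoxyphenyl]magnesium bromide | COc1cc([Mg]Br)ccc1OCc1ccccc1 | intermediate
6 | (2S)-1-(benzyloxy)-3-[4-(benzyloxy)-3-methoxyphenyl]propan-2-ol | COc1cc(C[C@@H](COCc2ccccc2)O)ccc1OCc1ccccc1 | intermediate
7 | 3-(benzyloxy)-4-{[(2R)-1-(benzyloxy)-3-[4-(benzyloxy)-3-methoxyphenyl]propan-2-yl]oxy}-5-methoxybenzaldehyde | COc1cc(C[C@H](COCc2ccccc2)Oc2c(OCc3ccccc3)cc(C=O)cc2OC)ccc1OCc1ccccc1 | intermediate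
8 | 3-hydroxy-4-{[(2R)-1-hydroxy-3-(4-hydroxy-3-methoxyphenyl)propan-2-yl]oxy}-5-methoxybenzaldehyde | COc1cc(C[C@H](CO)Oc2c(O)cc(C=O)cc2OC)ccc1O | intermediate
9 | 3-hydroxy-4-{[(2R)-1-hydroxy-3-(3-methoxy-4-oxocyclohexa-2,5-dien-1-ylidene)propan-2-yl]oxy}-5-methoxybenzaldehyde (p-quinone methide, either alkene geometry) | COC1=CC(=C[C@H](CO)Oc2c(O)cc(C=O)cc2OC)C=CC1=O | intermediate
10 | (2S,3S)-3-(4-hydroxy-3-methoxyphenyl)-2-(hydroxymethyl)-8-methoxy-2,3-dihydro-1,4-benzodioxine-6-carbaldehyde | COc1cc([C@@H]2Oc3cc(C=O)cc(OC)c3O[C@H]2CO)ccc1O | intermediate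
11 | (7'S,8'S)-nocomtal, (2E)-3-[(2S,3S)-3-(4-hydroxy-3-methoxyphenyl)-2-(hydroxymethyl)-8-methoxy-2,3-dihydro-1,4-benzodioxin-6-yl]prop-2-enal | COc1cc([C@@H]2Oc3cc(/C=C/C=O)cc(OC)c3O[C@H]2CO)ccc1O | target

Total step count: 6. Longest linear sequence: 5 steps (steps 2–6 from bromide 3; equally steps 1 and 3–6 from aldehyde 1).

Steps most likely to fail

Step 5 (key step). The oxidant may also attack the ring-B phenol or re-oxidise the phenol of the product, and a kinetically controlled ring closure may give part of the cis ring. The fallback separates oxidation from ring closure; it sets out from 8 and comes back at 10. DDQ (1.05 equiv) in MeOH–CH2Cl2 at 0 °C should take 8 through the same quinone methide, now captured by the solvent, to the benzylic methyl ether 3-hydroxy-4-{[(2S)-1-hydroxy-3-(4-hydroxy-3-methoxyphenyl)-3-methoxypropan-2-yl]oxy}-5-methoxybenzaldehyde F1, as both C7' epimers; the C8' centre is spatially unchanged and only its descriptor changes. TsOH·H2O (10 mol %) in MeCN at rt should then ionise the p-hydroxybenzylic ether and close the ring under thermodynamic control to the trans compound 10.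

Step 3. Elimination of the activated secondary alcohol towards the conjugated alkene and slow attack by the doubly ortho-substituted phenoxide may erode the coupling. The fallback moves the etherification to a carbon alpha to an ester, where substitution is fast; it sets out from Grignard reagent 5 and phenol 2 and comes back at 8. Reagent 5 and commercial methyl (2S)-oxirane-2-carboxylate (CuBr·SMe2 cat., THF, −40 °C) should give methyl (2S)-3-[4-(benzyloxy)-3-methoxyphenyl]-2-hydroxypropanoate F2. A Mitsunobu reaction of F2 with 2 (PPh3, DIAD, THF) should give, with inversion, methyl (2R)-2-[2-(benzyloxy)-4-formyl-6-methoxyphenoxy]-3-[4-(benzyloxy)-3-methoxyphenyl]propanoate F3. LiBH4 (THF, 0 °C) should reduce ester and formyl group to (2R)-2-[2-(benzyloxy)-4-(hydroxymethyl)-6-methoxyphenoxy]-3-[4-(benzyloxy)-3-methoxyphenyl]propan-1-ol F4. MnO2 (CH2Cl2, rt) should re-oxidise only the benzylic alcohol to 3-(benzyloxy)-4-{[(2R)-1-[4-(benzyloxy)-3-methoxyphenyl]-3-hydroxypropan-2-yl]oxy}-5-methoxybenzaldehyde F5. Brief hydrogenolysis of the two aryl benzyl ethers (H2, Pd/C, EtOAc) should then give 8.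

Step 4. The aryl aldehyde may be reduced while the slower primary alkyl benzyl ether is still being cleaved. The fallback is a non-reductive Lewis-acid debenzylation; it sets out from 7 and comes back at 8 without a new isolated compound. BCl3 (CH2Cl2, −78 °C) with pentamethylbenzene as benzyl-cation scavenger, quenched with MeOH at −78 °C, should cleave all three benzyl ethers and leave the aldehyde, the methyl ethers and the secondary alkyl aryl ether intact.

Further compounds
F1 | step 5 | 3-hydroxy-4-{[(2S)-1-hydroxy-3-(4-hydroxy-3-methoxyphenyl)-3-methoxypropan-2-yl]oxy}-5-methoxybenzaldehyde (both C3 epimers) | COc1cc(C(OC)[C@H](CO)Oc2c(O)cc(C=O)cc2OC)ccc1O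
F2 | step 3 | methyl (2S)-3-[4-(benzyloxy)-3-methoxyphenyl]-2-hydroxypropanoate | COc1cc(C[C@@H](C(=O)OC)O)ccc1OCc1ccccc1
F3 | step 3 | methyl (2R)-2-[2-(benzyloxy)-4-formyl-6-methoxyphenoxy]-3-[4-(benzyloxy)-3-methoxyphenyl]propanoate | COc1cc(C[C@H](C(=O)OC)Oc2c(OCc3ccccc3)cc(C=O)cc2OC)ccc1OCc1ccccc1
F4 | step 3 | (2R)-2-[2-(benzyloxy)-4-(hydroxymethyl)-6-methoxyphenoxy]-3-[4-(benzyloxy)-3-methoxyphenyl]propan-1-ol | COc1cc(C[C@H](CO)Oc2c(OCc3ccccc3)cc(CO)cc2OC)ccc1OCc1ccccc1
F5 | step 3 | 3-(benzyloxy)-4-{[(2R)-1-[4-(benzyloxy)-3-methoxyphenyl]-3-hydroxypropan-2-yl]oxy}-5-methoxybenzaldehyde | COc1cc(C[C@H](CO)Oc2c(OCc3ccccc3)cc(C=O)cc2OC)ccc1OCc1ccccc1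
F0 | step 4 | none | none
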